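**Retrosynthetic overview**

- The target 16 is cut at the prenyl ether to 7-hydroxy-3',4'-dimethoxyisoflavone 14, which comes from 7-benzyloxy-5-bromo isoflavone 12 by one hydrogenolysis that removes both C5–Br and O-benzyl.
- Feature used: in ring A the neighbouring carbons C8a and C4a carry O1 and the C4 carbonyl. This ortho oxygen/acyl pair is what an aryne gives when it takes up an oxygen nucleophile and then an acyl electrophile.
- Key disconnection of 12: O1–C8a and C4–C4a, leading to aryne 11 (from silyl triflate 5) and formyl ester enol 9, which already holds C2, C3, C4 and ring B. Rings A and B come from the starting materials; the pyranone (ring C) is the only ring formed.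
- 5 comes from 4-(benzyloxy)phenol (dibromination, O-silylation, Br–Li exchange/retro-Brook/triflation); 9 comes from methyl homoveratrate by Claisen formylation.
- Bromine at the future C5 serves only to steer the aryne addition. Benzyl stands in for prenyl because a prenyl alkene would not survive the bromine removal.

Key step: step 5

Remark: the target has no stereocentre and its side-chain alkene carries two identical methyl groups, so no stereocontrol is needed.

**Route**

Step 1
Reactants: 1 4-(benzyloxy)phenol
Product: 2 4-(benzyloxy)-2,6-dibromophenol
Conditions: NBS (2.05 equiv), i-Pr2NH (10 mol %), CH2Cl2, 0 °C → rt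
Reagents that add atoms: N-bromosuccinimide, O=C1CCC(=O)N1Br
Why: Amine-mediated electrophilic aromatic bromination with NBS should place both bromines ortho to the free hydroxyl group, the stronger director (para is blocked by the benzyl ether), and forms no HBr that could endanger the benzyl ether.

Step 2
Reactants: 2 4-(benzyloxy)-2,6-dibromophenol
Product: 3 [4-(benzyloxy)-2,6-dibromophenoxy]trimethylsilane
Conditions: HMDS, THF, 70 °C; volatiles removed in vacuo, used crude
Reagents that add atoms: hexamethyldisilazane, C[Si](C)(C)N[Si](C)(C)C
Why: O-Silylation of a phenol with HMDS is driven by loss of ammonia and should give the silyl ether cleanly enough to be used after evaporation.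

Step 3
Reactants: 3 [4-(benzyloxy)-2,6-dibromophenoxy]trimethylsilane
Product: 5 4-(benzyloxy)-2-bromo-6-(trimethylsilyl)phenyl trifluoromethanesulfonate, via lithium 4-(benzyloxy)-2-bromo-6-(trimethylsilyl)phenoxide 4 (not isolated)
Conditions: n-BuLi (1.05 equiv), THF, −78 °C; then Tf2O (1.2 equiv), −78 °C → rt
Reagents that add atoms: trifluoromethanesulfonic anhydride, O=S(=O)(OS(=O)(=O)C(F)(F)F)C(F)(F)F
Why: Bromine–lithium exchange at one of the two equivalent bromines gives an aryllithium ortho to the silyloxy group, which undergoes the anionic 1,3-O→C silyl shift (retro-Brook rearrangement) to phenoxide 4; the remaining bromine is meta to the carbanion and cannot be eliminated, and the phenoxide is then O-sulfonylated by Tf2O.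

Step 4
Reactants: 6 methyl (3,4-dimethoxyphenyl)acetate; 7 methyl formate
Product: 9 methyl (Z)-2-(3,4-dimethoxyphenyl)-3-hydroxyacrylate, via sodium enolate of the formyl ester 8 (not isolated)
Conditions: NaH (2 equiv), HCO2Me (5 equiv), THF, 0 °C → rt; then cold 1 M HCl
Reagents that add atoms: none
Why: Crossed Claisen condensation (C-formylation): methyl formate has no α-hydrogen and is the more electrophilic ester, the reaction is driven by irreversible formation of the stabilised enolate 8, and acidification should give the enol in its Z form, held by the hydrogen bond from O–H to the ester carbonyl.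

Step 5
Reactants: 5 4-(benzyloxy)-2-bromo-6-(trimethylsilyl)phenyl trifluoromethanesulfonate; 9 methyl (Z)-2-(3,4-dimethoxyphenyl)-3-hydroxyacrylate
Product: 12 7-(benzyloxy)-5-bromo-3',4'-dimethoxyisoflavone, via cesium enolate of the formyl ester 10 (not isolated), via 5-(benzyloxy)-3-bromobenzyne 11 (not isolated)
Conditions: 5 (1.3 equiv), CsF (4 equiv), THF, 65 °C
Reagents that add atoms: none
Why: Proposed new method: fluoride removes the silyl group of 5 and triflate leaves to give aryne 11, while CsF turns enol 9 into enolate 10; the enolate oxygen adds to the aryne carbon remote from bromine (O1–C8a), and the aryl anion formed at the future C4a attacks the ester carbonyl and expels methoxide (C4–C4a). The closest known reactions are the annulation of arynes with methyl salicylates to xanthones (O-arylation, then intramolecular acyl capture) and the insertion of arynes into β-dicarbonyl compounds; new here is an acyclic enolate oxygen as the nucleophile. The pyranone ring closes in a 6-exo-trig addition–elimination at the ester, and no stereocentre is formed. Three selectivities are needed: regiochemistry on the aryne, O- over C-arylation, and a cis relation of aryloxy group and ester on the enol ether. The first is secured by bromine, whose inductive effect distorts the aryne so that the nucleophile enters at the distal carbon and the charge develops next to the halogen, overriding the weak opposite bias of the remote benzyloxy group; the second by the fully substituted, aryl-conjugated α-carbon set against an exposed terminal oxygen. The third rests on the enolate, whose two geometries interconvert readily (vinylogous carboxylate) and which should react as the cesium-bridged U-shaped contact ion pair in weakly polar THF, a solvent that also slows proton transfer to the aryl anion.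

Step 6
Reactants: 12 7-(benzyloxy)-5-bromo-3',4'-dimethoxyisoflavone
Product: 14 7-hydroxy-3',4'-dimethoxyisoflavone, via 7-(benzyloxy)-3',4'-dimethoxyisoflavone 13 (not isolated)
Conditions: H2 (1 atm), 10% Pd/C, NaOAc (1.5 equiv), THF–MeOH, rt
Reagents that add atoms: none
Why: Palladium-catalysed hydrogenolysis should cleave the activated C5–Br bond (acetate takes up the HBr and does not poison the debenzylation) and then the benzylic C–O bond of the aryl benzyl ether, while the C2=C3 bond of the chromone, a vinylogous ester, is reduced much more slowly at 1 atm and room temperature, so the reaction is stopped when 13 is consumed.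

Step 7
Reactants: 14 7-hydroxy-3',4'-dimethoxyisoflavone; 15 prenyl bromide
Product: 16 7-prenyloxy-3',4'-dimethoxyisoflavone
Conditions: 15 (1.2 equiv), K2CO3 (2 equiv), acetone, reflux
Reagents that add atoms: none
Why: Williamson ether synthesis: the acidic 7-hydroxyl (a vinylogous acid through the chromone carbonyl) is the only nucleophilic site, carbonate deprotonates it, and SN2 attack at the primary allylic carbon of prenyl bromide should give the ether without SN2' or C-alkylation.

**Compound list**

1 | 4-(benzyloxy)phenol | Oc1ccc(OCc2ccccc2)cc1 | starting material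
2 | 4-(benzyloxy)-2,6-dibromophenol | Oc1c(Br)cc(OCc2ccccc2)cc1Br | intermediate
3 | [4-(benzyloxy)-2,6-dibromophenoxy]trimethylsilane | C[Si](C)(C)Oc1c(Br)cc(OCc2ccccc2)cc1Br | intermediate
4 | lithium 4-(benzyloxy)-2-bromo-6-(trimethylsilyl)phenoxide | [Li+].[O-]c1c(Br)cc(OCc2ccccc2)cc1[Si](C)(C)C | intermediate (not isolated)
5 | 4-(benzyloxy)-2-bromo-6-(trimethylsilyl)phenyl trifluoromethanesulfonate | C[Si](C)(C)c1cc(OCc2ccccc2)cc(Br)c1OS(=O)(=O)C(F)(F)F | intermediate
6 | methyl (3,4-dimethoxyphenyl)acetate | COC(=O)Cc1ccc(OC)c(OC)c1 | starting material
7 | methyl formate | COC=O | starting material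
8 | sodium (Z)-2-(3,4-dimethoxyphenyl)-3-methoxy-3-oxoprop-1-en-1-olate | COC(=O)/C(=C\[O-])c1ccc(OC)c(OC)c1.[Na+] | intermediate (not isolated)
9 | methyl (Z)-2-(3,4-dimethoxyphenyl)-3-hydroxyacrylate | COC(=O)/C(=C\O)c1ccc(OC)c(OC)c1 | intermediate
10 | cesium (Z)-2-(3,4-dimethoxyphenyl)-3-methoxy-3-oxoprop-1-en-1-olate | COC(=O)/C(=C\[O-])c1ccc(OC)c(OC)c1.[Cs+] | intermediate (not isolated)
11 | 5-(benzyloxy)-3-bromobenzyne (5-(benzyloxy)-3-bromo-1,2-didehydrobenzene) | BrC1=CC(OCc2ccccc2)=CC#C1 | intermediate (not isolated)
12 | 7-(benzyloxy)-5-bromo-3',4'-dimethoxyisoflavone | COc1ccc(-c2coc3cc(OCc4ccccc4)cc(Br)c3c2=O)cc1OC | intermediate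
13 | 7-(benzyloxy)-3',4'-dimethoxyisoflavone | COc1ccc(-c2coc3cc(OCc4ccccc4)ccc3c2=O)cc1OC | intermediate (not isolated)
14 | 7-hydroxy-3',4'-dimethoxyisoflavone | COc1ccc(-c2coc3cc(O)ccc3c2=O)cc1OC | intermediate
15 | prenyl bromide (1-bromo-3-methylbut-2-ene) | CC(C)=CCBr | starting material
16 | 7-prenyloxy-3',4'-dimethoxyisoflavone | COc1ccc(-c2coc3cc(OCC=C(C)C)ccc3c2=O)cc1OC | target

**Step count**

Total: 7 steps. Longest linear sequence: 6 steps (steps 1, 2, 3, 5, 6, 7 from 4-(benzyloxy)phenol); step 4 is a one-step branch.

**Steps most likely to fail**

1. Step 5 (proposed new method). Three processes may divert it.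
   - C-arylation of the enolate at its α-carbon, followed by capture of the formyl group, which amounts to aryne insertion into the C–CHO bond.
   - O-arylation through the extended enolate geometry, which puts the aryloxy group trans to the ester, so the aryl anion cannot reach it and is simply protonated.
   - Loss of bromide from the ortho-bromoaryl anion before the acyl capture.

   Fallback by known chemistry, from 6 back to 14: 6 is saponified (LiOH, THF–H2O) to (3,4-dimethoxyphenyl)acetic acid F1. Resorcinol is acylated with F1 in BF3·OEt2 at about 85 °C (Friedel–Crafts acylation) to give 1-(2,4-dihydroxyphenyl)-2-(3,4-dimethoxyphenyl)ethan-1-one F2. The one-carbon ring closure of this deoxybenzoin with DMF, BF3·OEt2 and MsCl should give 14, and step 7 follows unchanged. Steps 1–3, 5 and 6 are then not needed.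

2. Step 6. The C2=C3 bond of the chromone may be reduced once bromine and benzyl are gone, or the catalyst may stall on bromide before debenzylation is complete.
   Fallback without hydrogen gas, from 12 back to 14: the C–Br bond is reduced under homogeneous palladium catalysis with formate as hydride source (Pd(OAc)2, PPh3, HCO2Na, DMF, 80 °C), and 13 is isolated this time. The benzyl ether is then cleaved with BCl3 and pentamethylbenzene in CH2Cl2 at −78 °C to give 14.

3. Step 3. A second bromine–lithium exchange, attack of butyllithium at silicon, or incomplete silyl migration may give mixtures that are carried into the triflation.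
   Fallback that avoids the silyl shift, from 2 back to 5: 2 is converted with n-BuLi (2.1 equiv) into the C,O-dilithio species and quenched with TMSCl (2.2 equiv) to give [4-(benzyloxy)-2-bromo-6-(trimethylsilyl)phenoxy]trimethylsilane F3. The O-silyl group is removed with K2CO3 in MeOH to give 4-(benzyloxy)-2-bromo-6-(trimethylsilyl)phenol F4, which is purified and converted with Tf2O and pyridine in CH2Cl2 at 0 °C into 5.

**Further compounds**

F1 | step 5 | (3,4-dimethoxyphenyl)acetic acid | OC(=O)Cc1ccc(OC)c(OC)c1
F2 | step 5 | 1-(2,4-dihydroxyphenyl)-2-(3,4-dimethoxyphenyl)ethan-1-one | COc1ccc(CC(=O)c2ccc(O)cc2O)cc1OC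
F0 | step 6 | none | none
F3 | step 3 | [4-(benzyloxy)-2-bromo-6-(trimethylsilyl)phenoxy]trimethylsilane | C[Si](C)(C)Oc1c(Br)cc(OCc2ccccc2)cc1[Si](C)(C)C
F4 | step 3 | 4-(benzyloxy)-2-bromo-6-(trimethylsilyl)phenol | Oc1c(Br)cc(OCc2ccccc2)cc1[Si](C)(C)C
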